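Readings and results are simulated with made-up constants.

You face 5 questions on 4 flasks, and one dimensionless number reaches the part that the readings can reach.

| setting | larch | dawn | autumn | midnight | summer |
|---|---|---|---|---|---|
| J | 20 mM | 20 mM | 20 mM | 20 mM | 20 mM |
| X | 1.2 equiv | 1.20 equiv | 1.20 equiv | 1.20 equiv | 1.20 equiv |
| Z | 3 mM | 2.00 mM | 2.00 mM | 2.00 mM | 2.00 mM |
| temperature | 25 °C | 25 °C | −25 °C | 0 °C |  |
| remark | run made earlier |  |  |  | at −25 °C until 30 h, from then on at 25 °C |
| time |  | 2.5 d | 2.5 d | 2.5 d | 2.5 d |

larch run (percent of the J charged)

| time / h | D / % | J / % |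
|---|---|---|
| 1.00 | 0.2 | 93.2 |
| 3.00 | 1.0 | 80.9 |
| 6.00 | 5.8 | 68.7 |
| 8.00 | 9.6 | 64.0 |
| 12.0 | 16.7 | 56.2 |

(scatter of a reading: 1 percentage point)

- steps that have been proposed: J + X <-> L; L -> D; J + Z -> E
- the earlier runs do not show what temperature does; that part of a forecast is a guess
- no earlier run changes the charge of Z; that part of a forecast is a guess

- which flask leads in amount of D, in percent of the J charged ("all alike" within 1.5 percentage points) (dawn / autumn / midnight / summer / all alike)
- how much D is there at the end, in percent of the J charged: dawn
- how much D is there at the end, in percent of the J charged: autumn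
- how much D is there at the end, in percent of the J charged: midnight
- how much D is there at the end, in percent of the J charged: summer

1. Follow one J molecule to its fork: it goes through L to D, or it meets Z and ends as E. By the proposed step each Z takes one J, so if I take Z as used up, the share of J left for D in dawn is φ = 1 − [Z]/[J] = 90.0 %.

2. Between 8.00 h and 12.0 h the larch run gains D at ρ = 0.0178 /h, as a fraction of the charge. I let dawn start at this rate and slow in proportion to what remains of φ, so its filling time is τ = φ/ρ = 50.7 h.

3. Then N = t/τ, for dawn 1.18, is the filling number (a Damköhler number), which counts the filling times a flask has had, and D = φ(1 − e^−N). My reckoning for dawn is therefore 62.4 %.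

4. For summer I count the cold hours as nothing, which is a guess. The 30.0 h that remain give N = 0.592 and 40.2 %, so in my reckoning dawn holds more D than summer.

5. Was one number enough? Larch at 12.0 h, with its own φ of 85.0 %, gives 18.8 % against the reading of 16.7 %, and that gap of 2.1 percentage points stands against a scatter of 1 point: N does not hold the early lag of D. Temperature is not in N either, so I give no figure for autumn or midnight.

The forecast names dawn as leader, with 60 % for dawn, 0.5 % for autumn, 9 % for midnight and 42 % for summer, and it says of the cold flasks: “Temperature is a guess”. It differs from my reckoning on dawn and summer, and it commits to figures for the cold flasks where I do not.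

The flasks give 65.3 % in dawn, 0 % in autumn, 1.83 % in midnight and 43.9 % in summer, so dawn leads.

    J + X ⇌ L (K = 88.0 /M, k = 0.0350 /M/min, Ea = 78.0 kJ/mol, ΔH = −46.0 kJ/mol)
    L → D (k = 0.00180 /min, Ea = 86.0 kJ/mol)
    J + Z → E (k = 0.150 /M/min, Ea = 52.0 kJ/mol)
    (constants at 25 °C)

The forecast's 9 % for midnight stands against 1.83 %, and N, which has no temperature in it, gave no figure there. At the end of dawn E stands at 9.90 %, with Z at 1.04 % of its own charge. Carried to 25.0 d, N for dawn becomes 11.8 and gives 90.0 % of D, and the dawn flask then holds 89.9 %.

Read the summer flask at 6.0 d instead: 114 h of warm time give N = 2.25 and so 80.5 %. The computed flask holds 79.3 % of D.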